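**Retrosynthetic overview**

1. Last bonds: the C7 hydroxyl is freed from a 2-naphthylmethyl ether after the stearate has been placed on the only free hydroxyl (C10); the C10 carbinol comes from a C10 ketone by Felkin–Anh reduction.
2. C9–C10: the ketone comes from addition of a dithiane acyl-anion equivalent (C10–C19) to a γ-lactone (C1–C9, C9 = lactone carbonyl); silane reduction of the lactol sets C9.
3. C7–C8: the lactone comes from a diazoacetate by intramolecular rhodium-carbene insertion into a C7–H bond. This closes the only ring of the target (O, C6, C7, C8, C9), first as a lactone, and the ring is never reopened.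
4. Enabling feature: the ring oxygen joins C6 to C9, so C9 can be an ester carbonyl whose α-carbon C8 carries the carbene exactly 1,5 to C7; the C7–H bond is activated by the oxygen that becomes the ring hydroxyl.
5. The diazoacetate comes from (R)-glycidol (C5–C7 and the C6 configuration), n-BuMgCl (C1–C4) and bromoacetyl bromide (C8, C9); C7, C9 and C10 are then set in turn by the insertion, the lactol reduction and the ketone reduction.

Key step: step 5

Remark on locants: C1–C19 are those of the nonadec-18-ene chain (C1–C5 pentyl, C6–C9 ring carbons, C10 the ester carbinol, C18=C19 the alkene).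
Assumption: the (4S) enantiomer of the MPPIM catalyst is taken as the one matched to the (S)-configured diazoacetate; if the pairing is the reverse, the (4R) catalyst is used in the same way.

**Route**

Step 1
Reactants: 1 (R)-glycidol
Product: 2 (S)-2-[(naphthalen-2-ylmethoxy)methyl]oxirane
Conditions: NaH, 2-(bromomethyl)naphthalene, n-Bu4NI (cat.), THF/DMF, 0 °C to rt
Reagents that add atoms: 2-(bromomethyl)naphthalene, BrCc1ccc2ccccc2c1
Why: Williamson etherification of the primary alkoxide does not touch the stereocentre (the Payne rearrangement of the glycidol alkoxide is degenerate and returns the same enantiomer); the descriptor changes from R to S only because the substituent priorities change.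

Step 2
Reactants: 2 (S)-2-[(naphthalen-2-ylmethoxy)methyl]oxirane; 3 n-butylmagnesium chloride
Product: 4 (S)-1-(naphthalen-2-ylmethoxy)heptan-2-ol
Conditions: CuI (10 mol%), THF, −30 °C; then aq. NH4Cl
Reagents that add atoms: none
Why: Copper-catalysed Grignard opening of the terminal epoxide (SN2 at the CH2 carbon) joins C4 to C5 and leaves the carbinol centre C6 untouched.

Step 3
Reactants: 4 (S)-1-(naphthalen-2-ylmethoxy)heptan-2-ol; 5 bromoacetyl bromide
Product: 6 (S)-1-(naphthalen-2-ylmethoxy)heptan-2-yl 2-bromoacetate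
Conditions: NaHCO3, MeCN, 0 °C
Reagents that add atoms: none
Why: Esterification of the secondary alcohol by the acyl bromide, with retention at C6, brings in C8 and C9.

Step 4
Reactants: 6 (S)-1-(naphthalen-2-ylmethoxy)heptan-2-yl 2-bromoacetate
Product: 7 (S)-1-(naphthalen-2-ylmethoxy)heptan-2-yl 2-diazoacetate
Conditions: N,N′-ditosylhydrazine, DBU, THF, 0 °C
Reagents that add atoms: N,N′-ditosylhydrazine, Cc1ccc(cc1)S(=O)(=O)NNS(=O)(=O)c1ccc(C)cc1
Why: Diazo formation by the ditosylhydrazine method: N-alkylation of the hydrazide by the bromoacetate and base-induced loss of two sulfinate ions (Bamford–Stevens-type elimination) should give the diazoacetate at 0 °C without touching the ether or the stereocentre.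

Step 5
Reactants: 7 (S)-1-(naphthalen-2-ylmethoxy)heptan-2-yl 2-diazoacetate
Product: 8 (4S,5S)-4-(naphthalen-2-ylmethoxy)-5-pentyloxolan-2-one
Conditions: Rh2(4S-MPPIM)4 (1 mol%) [MPPIM = methyl 1-(3-phenylpropanoyl)-2-oxoimidazolidine-4-carboxylate], CH2Cl2, reflux, 7 added over 10 h
Reagents that add atoms: none
Why: The divalent rhodium carboxamidate expels N2 from 7 to give a rhodium carbene at C8, which inserts into a C7–H bond through a concerted, asynchronous three-centre transition state in which hydride character passes from C7 to the carbene carbon as the C7–C8 bond forms, with retention at C7. The closest known reaction type is the insertion of secondary alkyl diazoacetates catalysed by Rh2(MEPY)4 or Rh2(MPPIM)4, including 1,3-dialkoxypropan-2-yl diazoacetates, which give cis-4-alkoxy-5-substituted butyrolactones. The ring closed is the five-membered lactone O–C9–C8–C7–C6, formed by 1,5-insertion (the carbene carbon bonds to the fifth atom of the chain it heads). The new stereocentre C7 (S) is set by the choice between the two diastereotopic C7–H bonds: the chiral ligand sphere selects the hydrogen whose insertion places the naphthylmethoxy group cis to the pentyl group, and the resident C6 centre reinforces the matched catalyst. The step needs site selectivity for C7–H over the equally 1,5-placed C5–H of the pentyl chain and over capture of the carbene by the ether oxygen; the lone pair on the C7 oxygen activates C7–H towards the electrophilic carbene, the electron-rich carboxamidate ligands make the carbene selective enough to respond to this activation, and slow addition suppresses carbene dimerisation.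

Step 6
Reactants: 9 1,3-dithiane; 10 9-bromonon-1-ene
Product: 12 2-(non-8-en-1-yl)-1,3-dithiane, via 2-lithio-1,3-dithiane 11 (not isolated)
Conditions: n-BuLi, THF, −30 °C; then 10, −78 °C to 0 °C
Reagents that add atoms: none
Why: Corey–Seebach alkylation: the dithiane carbanion displaces the primary bromide (SN2) and C10 is masked at the ketone oxidation level.

Step 7
Reactants: 12 2-(non-8-en-1-yl)-1,3-dithiane; 8 (4S,5S)-4-(naphthalen-2-ylmethoxy)-5-pentyloxolan-2-one
Product: 14 (4S,5S)-4-(naphthalen-2-ylmethoxy)-2-[2-(non-8-en-1-yl)-1,3-dithian-2-yl]-5-pentyloxolan-2-ol (mixture of C2 epimers), via 2-lithio-2-(non-8-en-1-yl)-1,3-dithiane 13 (not isolated)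
Conditions: n-BuLi, THF, −20 °C, 3 h; then 8, −78 °C; then aq. NH4Cl
Reagents that add atoms: none
Why: Acylation of a dithiane acyl-anion equivalent by a lactone, which stops at the lithium lactolate at −78 °C, forms the C9–C10 bond; C9 stays an epimeric hemiketal centre that is resolved in step 8.

Step 8
Reactants: 14 (4S,5S)-4-(naphthalen-2-ylmethoxy)-2-[2-(non-8-en-1-yl)-1,3-dithian-2-yl]-5-pentyloxolan-2-ol
Product: 15 2-[(2R,4S,5S)-4-(naphthalen-2-ylmethoxy)-5-pentyloxolan-2-yl]-2-(non-8-en-1-yl)-1,3-dithiane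
Conditions: Et3SiH, BF3·OEt2, CH2Cl2, −78 °C to −40 °C
Reagents that add atoms: none
Why: Lewis-acid ionisation of the hemiketal to a five-membered oxocarbenium ion and silane reduction (the lactone-to-C-glycoside sequence): hydride should attack on the inside of the envelope in which the C7 alkoxy group is pseudo-axial, cis to that oxygen, so that the C10 substituent ends trans to both the C7 oxygen and the pentyl group, C9 (R).

Step 9
Reactants: 15 2-[(2R,4S,5S)-4-(naphthalen-2-ylmethoxy)-5-pentyloxolan-2-yl]-2-(non-8-en-1-yl)-1,3-dithiane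
Product: 16 1-[(2R,4S,5S)-4-(naphthalen-2-ylmethoxy)-5-pentyloxolan-2-yl]dec-9-en-1-one
Conditions: MeI, CaCO3, MeCN/H2O (4:1), 45 °C
Reagents that add atoms: water, O
Why: Alkylative dithioacetal hydrolysis: S-methylation turns the dithiane into a leaving group and water captures the thionium ion, under near-neutral conditions that should not epimerise C9.

Step 10
Reactants: 16 1-[(2R,4S,5S)-4-(naphthalen-2-ylmethoxy)-5-pentyloxolan-2-yl]dec-9-en-1-one
Product: 17 (1R)-1-[(2R,4S,5S)-4-(naphthalen-2-ylmethoxy)-5-pentyloxolan-2-yl]dec-9-en-1-ol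
Conditions: LiBH(s-Bu)3 (L-Selectride), THF, −78 °C; then aq. NH4Cl
Reagents that add atoms: none
Why: Felkin–Anh reduction of the α-alkoxy ketone: the bulky, non-chelating hydride attacks anti to the C9–O ring bond and should give the threo alcohol, C10 (R).

Step 11
Reactants: 17 (1R)-1-[(2R,4S,5S)-4-(naphthalen-2-ylmethoxy)-5-pentyloxolan-2-yl]dec-9-en-1-ol; 18 octadecanoyl chloride
Product: 19 (1R)-1-[(2R,4S,5S)-4-(naphthalen-2-ylmethoxy)-5-pentyloxolan-2-yl]dec-9-en-1-yl octadecanoate
Conditions: pyridine, DMAP (cat.), CH2Cl2, 0 °C to rt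
Reagents that add atoms: none
Why: DMAP-catalysed acylation of the only free hydroxyl fixes the ester at C10 without any question of regiochemistry.

Step 12
Reactants: 19 (1R)-1-[(2R,4S,5S)-4-(naphthalen-2-ylmethoxy)-5-pentyloxolan-2-yl]dec-9-en-1-yl octadecanoate
Product: 20 (1R)-1-[(2R,4S,5S)-4-hydroxy-5-pentyloxolan-2-yl]dec-9-en-1-yl octadecanoate
Conditions: DDQ, CH2Cl2/pH 7 buffer (10:1), 0 °C to rt
Reagents that add atoms: none
Why: Oxidative cleavage of the naphthylmethyl ether by DDQ (hydride abstraction to an oxocarbenium ion, then hydrolysis) should free the C7 hydroxyl and leave the ester and the terminal alkene untouched.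

**Compound list**

1 | (R)-glycidol, (2R)-oxiran-2-ylmethanol | OC[C@@H]1CO1 | starting material
2 | (S)-2-[(naphthalen-2-ylmethoxy)methyl]oxirane | C(OCc1ccc2ccccc2c1)[C@@H]3CO3 | intermediate
3 | n-butylmagnesium chloride | CCCC[Mg]Cl | starting material
4 | (S)-1-(naphthalen-2-ylmethoxy)heptan-2-ol | CCCCC[C@H](O)COCc1ccc2ccccc2c1 | intermediate
5 | bromoacetyl bromide | BrCC(Br)=O | starting material
6 | (S)-1-(naphthalen-2-ylmethoxy)heptan-2-yl 2-bromoacetate | CCCCC[C@H](OC(=O)CBr)COCc1ccc2ccccc2c1 | intermediate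
7 | (S)-1-(naphthalen-2-ylmethoxy)heptan-2-yl 2-diazoacetate | CCCCC[C@H](OC(=O)C=[N+]=[N-])COCc1ccc2ccccc2c1 | intermediate
8 | (4S,5S)-4-(naphthalen-2-ylmethoxy)-5-pentyloxolan-2-one (cis lactone) | O=C1C[C@H](OCc2ccc3ccccc3c2)[C@H](CCCCC)O1 | intermediate
9 | 1,3-dithiane | C1CSCSC1 | starting material
10 | 9-bromonon-1-ene | C=CCCCCCCCBr | starting material
11 | 2-lithio-1,3-dithiane | [Li]C1SCCCS1 | intermediate (not isolated)
12 | 2-(non-8-en-1-yl)-1,3-dithiane | C=CCCCCCCCC1SCCCS1 | intermediate
13 | 2-lithio-2-(non-8-en-1-yl)-1,3-dithiane | C=CCCCCCCCC1([Li])SCCCS1 | intermediate (not isolated)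
14 | (4S,5S)-4-(naphthalen-2-ylmethoxy)-2-[2-(non-8-en-1-yl)-1,3-dithian-2-yl]-5-pentyloxolan-2-ol, both C2 epimers, in equilibrium with the open hydroxy ketone | C=CCCCCCCCC1(SCCCS1)C2(O)C[C@H](OCc3ccc4ccccc4c3)[C@H](CCCCC)O2 | intermediate
15 | 2-[(2R,4S,5S)-4-(naphthalen-2-ylmethoxy)-5-pentyloxolan-2-yl]-2-(non-8-en-1-yl)-1,3-dithiane | C=CCCCCCCCC1(SCCCS1)[C@H]2C[C@H](OCc3ccc4ccccc4c3)[C@H](CCCCC)O2 | intermediate
16 | 1-[(2R,4S,5S)-4-(naphthalen-2-ylmethoxy)-5-pentyloxolan-2-yl]dec-9-en-1-one | C=CCCCCCCCC(=O)[C@H]1C[C@H](OCc2ccc3ccccc3c2)[C@H](CCCCC)O1 | intermediate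
17 | (1R)-1-[(2R,4S,5S)-4-(naphthalen-2-ylmethoxy)-5-pentyloxolan-2-yl]dec-9-en-1-ol | C=CCCCCCCC[C@@H](O)[C@H]1C[C@H](OCc2ccc3ccccc3c2)[C@H](CCCCC)O1 | intermediate
18 | octadecanoyl chloride (stearoyl chloride) | CCCCCCCCCCCCCCCCCC(=O)Cl | starting material
19 | (1R)-1-[(2R,4S,5S)-4-(naphthalen-2-ylmethoxy)-5-pentyloxolan-2-yl]dec-9-en-1-yl octadecanoate | C=CCCCCCCC[C@@H](OC(=O)CCCCCCCCCCCCCCCCC)[C@H]1C[C@H](OCc2ccc3ccccc3c2)[C@H](CCCCC)O1 | intermediate
20 | (1R)-1-[(2R,4S,5S)-4-hydroxy-5-pentyloxolan-2-yl]dec-9-en-1-yl octadecanoate | C=CCCCCCCC[C@@H](OC(=O)CCCCCCCCCCCCCCCCC)[C@H]1C[C@H](O)[C@H](CCCCC)O1 | target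

**Step count and risks**

Total step count: 12. Longest linear sequence: 11 steps (steps 1–5, then 7–12); step 6 is the one-step side branch.

Steps most likely to fail:

1. Step 5. The carbene insertion may lose site or facial selectivity: insertion into the C5–H bond of the pentyl chain, insertion into the other diastereotopic C7–H bond if catalyst and substrate are mismatched, or capture of the carbene by the ether oxygen. The fallback sets out from 3 and comes back at 8, and makes the same C7–C8 bond by a Claisen-type ring closure. CuI-catalysed addition of 3 to commercial methyl (S)-oxirane-2-carboxylate at −78 °C should give methyl (S)-2-hydroxyheptanoate F1. Acetylation (Ac2O, pyridine, DMAP) gives methyl (S)-2-acetoxyheptanoate F2. LiN(SiMe3)2 in THF at −78 °C effects Dieckmann condensation to (5S)-4-hydroxy-5-pentylfuran-2(5H)-one F3. Hydrogenation over Rh/Al2O3 (H2, EtOAc) adds hydrogen to the face away from the pentyl group and should give (4S,5S)-4-hydroxy-5-pentyloxolan-2-one F4. 2-Naphthylmethyl trichloroacetimidate with catalytic TfOH in CH2Cl2 then gives 8.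

2. Step 8. A dithiane sulfur may migrate to the cationic C9 (ring expansion), or hydride may be delivered from the wrong face of the oxocarbenium ion. The fallback sets out from 8 and comes back at 17; it needs neither the dithiane nor the oxocarbenium ion and forms the O–C9 bond by oxidative cyclisation. i-Bu2AlH (CH2Cl2, −78 °C) gives (4S,5S)-4-(naphthalen-2-ylmethoxy)-5-pentyloxolan-2-ol F8. Wittig methylenation (Ph3P=CH2, THF) gives (4S,5S)-4-(naphthalen-2-ylmethoxy)dec-1-en-5-ol F9. Mukaiyama aerobic oxidative cyclisation (Co(modp)2 [modp = 1-morpholinocarbamoyl-4,4-dimethylpentane-1,3-dionate], a divalent cobalt complex, O2, t-BuOOH, i-PrOH, 55 °C), which is 2,5-trans selective, should give [(2R,4S,5S)-4-(naphthalen-2-ylmethoxy)-5-pentyloxolan-2-yl]methanol F10. Dess–Martin periodinane gives (2R,4S,5S)-4-(naphthalen-2-ylmethoxy)-5-pentyloxolane-2-carbaldehyde F11. Chelation-controlled addition (MgBr2·OEt2, CH2Cl2/Et2O, −78 °C) of non-8-en-1-ylmagnesium bromide F12, made from 10 and magnesium, should give the threo alcohol 17.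

3. Step 7. The hindered, strongly basic carbanion may deprotonate the lactone at C8, which leads to β-elimination of the naphthylmethoxide, or the addition may stall. The fallback sets out from 8 and comes back at 14, and moves the acylation to an open-chain amide. MeNH(OMe)·HCl with Me2AlCl (CH2Cl2, 0 °C) opens the lactone to (3S,4S)-4-hydroxy-N-methoxy-N-methyl-3-(naphthalen-2-ylmethoxy)nonanamide F5. Et3SiOTf and 2,6-lutidine give (3S,4S)-N-methoxy-N-methyl-3-(naphthalen-2-ylmethoxy)-4-(triethylsilyloxy)nonanamide F6. Carbanion 13 adds once to the Weinreb amide (stable chelated tetrahedral intermediate) to give (3S,4S)-3-(naphthalen-2-ylmethoxy)-1-[2-(non-8-en-1-yl)-1,3-dithian-2-yl]-4-(triethylsilyloxy)nonan-1-one F7. HF·pyridine removes the silyl group and the γ-hydroxy ketone closes to 14.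

**Further compounds**

F1 | step 5 | methyl (S)-2-hydroxyheptanoate | CCCCC[C@H](O)C(=O)OC
F2 | step 5 | methyl (S)-2-acetoxyheptanoate | CCCCC[C@H](OC(C)=O)C(=O)OC
F3 | step 5 | (5S)-4-hydroxy-5-pentylfuran-2(5H)-one | O=C1C=C(O)[C@H](CCCCC)O1
F4 | step 5 | (4S,5S)-4-hydroxy-5-pentyloxolan-2-one | O=C1C[C@H](O)[C@H](CCCCC)O1
F5 | step 7 | (3S,4S)-4-hydroxy-N-methoxy-N-methyl-3-(naphthalen-2-ylmethoxy)nonanamide | CON(C)C(=O)C[C@H](OCc1ccc2ccccc2c1)[C@H](CCCCC)O
F6 | step 7 | (3S,4S)-N-methoxy-N-methyl-3-(naphthalen-2-ylmethoxy)-4-(triethylsilyloxy)nonanamide | CON(C)C(=O)C[C@H](OCc1ccc2ccccc2c1)[C@H](CCCCC)O[Si](CC)(CC)CC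
F7 | step 7 | (3S,4S)-3-(naphthalen-2-ylmethoxy)-1-[2-(non-8-en-1-yl)-1,3-dithian-2-yl]-4-(triethylsilyloxy)nonan-1-one | C=CCCCCCCCC1(SCCCS1)C(=O)C[C@H](OCc2ccc3ccccc3c2)[C@H](CCCCC)O[Si](CC)(CC)CC
F8 | step 8 | (4S,5S)-4-(naphthalen-2-ylmethoxy)-5-pentyloxolan-2-ol (both C2 epimers) | OC1C[C@H](OCc2ccc3ccccc3c2)[C@H](CCCCC)O1
F9 | step 8 | (4S,5S)-4-(naphthalen-2-ylmethoxy)dec-1-en-5-ol | C=CC[C@H](OCc1ccc2ccccc2c1)[C@H](CCCCC)O
F10 | step 8 | [(2R,4S,5S)-4-(naphthalen-2-ylmethoxy)-5-pentyloxolan-2-yl]methanol | OC[C@H]1C[C@H](OCc2ccc3ccccc3c2)[C@H](CCCCC)O1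
F11 | step 8 | (2R,4S,5S)-4-(naphthalen-2-ylmethoxy)-5-pentyloxolane-2-carbaldehyde | O=C[C@H]1C[C@H](OCc2ccc3ccccc3c2)[C@H](CCCCC)O1
F12 | step 8 | non-8-en-1-ylmagnesium bromide | C=CCCCCCCC[Mg]Br
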